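**Strategy.** Everything rests on cutting ring C of the upper (gallocatechin) unit at C4–C4a and C2–C3: an aryloxycarbenium ion (O1=C2, built on the symmetric phloroglucinol ring A) is combined with an (E)-enol acetate that already sits on C8 of perbenzylated epicatechin. One chiral-acid-controlled oxa-Povarov event (formal inverse-electron-demand [4+2]) closes ring C, unites all three building blocks and sets C2, C3 and C4. It exploits the all-equatorial 2,3-trans-3,4-trans triad of ring C, the two equivalent ortho carbons of ring A, and the doubly benzylic C4 between two phloroglucinol-type rings. The precursors are a mixed O-aryl O-methyl acetal and a β-acetoxystyrene.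

Key step: step 7

Remarks on the chemistry:
- Flavan numbering is used throughout; "upper" is the gallocatechin unit, "lower" the epicatechin unit. The target is read as gallocatechin-(4α→8)-epicatechin, upper unit (2R,3S,4S), lower unit (2R,3R).
- The sense of induction of the chiral acid in step 7 cannot be predicted with confidence. The enantiomer that favours the (2R,3S,4S) upper unit is assigned by a first run.

**Step 1**
Reactants: 1 (−)-epicatechin
Product: 2 3,5,7,3′,4′-penta-O-benzyl-(−)-epicatechin, (2R,3R)-3,5,7-tris(benzyloxy)-2-[3,4-bis(benzyloxy)phenyl]chroman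
Conditions: NaH (6 equiv), BnBr (6 equiv), DMF, 0 °C → rt
Reagents that add atoms: benzyl bromide, BrCc1ccccc1
Why: Williamson etherification of the four phenoxides and the C3 alkoxide; no stereocentre is formed, and capping the 4′-phenol early at 0 °C removes the quinone-methide pathway that could epimerise C2.

**Step 2**
Reactants: 2 penta-O-benzylepicatechin
Product: 3 8-bromo-3,5,7,3′,4′-penta-O-benzylepicatechin, (2R,3R)
Conditions: NBS (1.0 equiv), CH2Cl2, −78 → 0 °C
Reagents that add atoms: N-bromosuccinimide, O=C1CCC(=O)N1Br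
Why: Electrophilic aromatic bromination of the phloroglucinol-type ring A, expected at C8 (between O1 and the 7-benzyloxy group) rather than at C6 or on the less activated catechol ring.

**Step 3**
Reactants: 3 8-bromo-penta-O-benzylepicatechin; 4 (E)-1,2-bis(4,4,5,5-tetramethyl-1,3,2-dioxaborolan-2-yl)ethene
Product: 5 2-[(E)-2-[(2R,3R)-3,5,7-tris(benzyloxy)-2-[3,4-bis(benzyloxy)phenyl]chroman-8-yl]ethenyl]-4,4,5,5-tetramethyl-1,3,2-dioxaborolane
Conditions: 4 (3 equiv), Pd(OAc)2 (5 mol %), SPhos (10 mol %), K3PO4, toluene/H2O (10:1), 80 °C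
Reagents that add atoms: none
Why: Suzuki–Miyaura cross-coupling in which one boryl group of 4 transmetalates and the other survives, with retention of the E geometry; the excess of 4 and the two ortho oxygens at C8 should hold back a second coupling.

**Step 4**
Reactants: 5 (E)-alkenylboronate
Product: 6 (E)-2-[(2R,3R)-3,5,7-tris(benzyloxy)-2-[3,4-bis(benzyloxy)phenyl]chroman-8-yl]ethenyl acetate
Conditions: Cu(OAc)2 (2 equiv), Et3N (3 equiv), 4 Å MS, air, MeCN/CH2Cl2, rt; chromatography on Et3N-deactivated silica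
Reagents that add atoms: copper diacetate, CC(=O)[O-].CC(=O)[O-].[Cu+2]
Why: Chan–Lam-type oxidative C–O coupling: the alkenyl group moves from boron to copper, and reductive elimination from a trivalent copper acetate forms the enol ester with retention of the E geometry.

**Step 5**
Reactants: 7 3,4,5-tris(benzyloxy)benzaldehyde
Product: 8 1,2,3-tris(benzyloxy)-5-(dimethoxymethyl)benzene
Conditions: HC(OMe)3 (3 equiv), p-TsOH·H2O (2 mol %), MeOH, rt; Et3N quench
Reagents that add atoms: trimethyl orthoformate, COC(OC)OC; methanol, CO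
Why: Acid-catalysed acetalisation driven to completion by the orthoformate as water scavenger; aryl benzyl ethers are inert.

**Step 6**
Reactants: 8 dimethyl acetal; 9 3,5-bis(benzyloxy)phenol
Product: 11 1,3-bis(benzyloxy)-5-{methoxy[3,4,5-tris(benzyloxy)phenyl]methoxy}benzene (racemic mixed acetal), via α-chlorobenzyl methyl ether 10 (not isolated)
Conditions: AcCl (1.2 equiv), CH2Cl2, 0 °C → rt, evaporate; then 9, NaH, THF/DMF, 0 °C → rt; Et3N-deactivated silica
Reagents that add atoms: acetyl chloride, CC(Cl)=O (chlorine of intermediate 10 only)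
Why: Acetal–acyl chloride exchange gives the α-chloro ether, which the sodium phenoxide substitutes at oxygen (Williamson-type, SN1-like) to the mixed acetal; the acetal carbon is formed racemic, which is irrelevant because it becomes planar in step 7.

**Step 7**
Reactants: 6 (E)-enol acetate; 11 mixed acetal
Product: 14 3-O-acetyl-5,7,3′,4′,5′-penta-O-benzylgallocatechin-(4α→8)-3,5,7,3′,4′-penta-O-benzylepicatechin, upper unit (2R,3S,4S), lower unit (2R,3R), via aryloxycarbenium ion 12 (not isolated), via C4 benzylic cation 13 (not isolated)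
Conditions: 11 (1.5 equiv, slow addition), 3,3′-bis(2,4,6-triisopropylphenyl)-1,1′-binaphthyl-2,2′-diyl N-triflylphosphoramide (10 mol %, enantiomer giving the 2R,3S,4S upper unit), 5 Å MS, toluene/CH2Cl2, −60 → −40 °C
Reagents that add atoms: none
Why: Proposed new method: the chiral acid protonates the more basic methoxy oxygen of 11 and releases the aryloxycarbenium ion 12 (a cationic 2-oxadiene) as a contact ion pair with the chiral phosphoramide anion; the acetoxy-bearing alkene carbon of 6 adds to C2 (Prins-type C2–C3 bond) because the 2,4,6-trioxygenated ring A of the epicatechin unit, not the weakly donating acetoxy group, polarises the alkene, and the doubly stabilised C4 cation 13 is then captured by an ortho carbon of the phloroglucinol ring (Friedel–Crafts C4–C4a bond), which returns the proton to the catalyst. The closest known reaction type is the Lewis-acid-mediated oxa-Povarov reaction of O-aryl O-methyl acetals with styrenes (formal inverse-electron-demand [4+2] cycloaddition), and catalyst control is modelled on chiral-acid Povarov and Prins chemistry, but an enantiofacially controlled oxa-Povarov reaction on substrates of this kind is not established. Ring C closes as the six-membered ring of the [4+2] manifold, its second bond by 6-exo-trig attack of the arene on the quinone-methide-like C4 cation. C2 and C3 are set together in the first bond formation, their trans relation by the E geometry of 6 in the all-equatorial chair-like arrangement (the usual 2,4-cis outcome of Povarov-type closures) and their absolute sense by the chiral anion; C4 is set in the ring closure, trans to the C3 acetoxy group (equatorial closure, backed by acetoxonium shielding of the cis face). The step needs regioselectivity in the alkene (secured by the weak acetate donor against the strong aryl donor), a single site of ring closure (secured by the symmetry of the 3,5-bis(benzyloxy)phenoxy ring, whose two ortho carbons are equivalent), chemoselectivity for the alkene over the free C6 of the epicatechin unit and over ring A of 11 (helped by slow addition of 11), and facial selectivity, which the remote (2R,3R) centres cannot supply and the catalyst must.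

**Step 8**
Reactants: 14 protected dimer acetate
Product: 15 5,7,3′,4′,5′-penta-O-benzylgallocatechin-(4α→8)-3,5,7,3′,4′-penta-O-benzylepicatechin (free upper 3-OH)
Conditions: NaOMe (0.3 equiv), MeOH/THF (1:1), 40 °C
Reagents that add atoms: none
Why: Base-catalysed transesterification (Zemplén conditions) removes the secondary acetate without touching benzyl ethers; no centre can epimerise because no phenol is free.

**Step 9**
Reactants: 15 decabenzyl dimer
Product: 16 gallocatechin-(4α→8)-epicatechin (target)
Conditions: H2 (1 atm), Pd(OH)2/C, THF/MeOH/H2O, rt; filtration and lyophilisation under argon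
Reagents that add atoms: none
Why: Hydrogenolysis of the nine aryl benzyl ethers and the one alkyl benzyl ether under neutral conditions should spare the acid-labile C4–C8 bond and all stereocentres.

**Compound list**

1 | (−)-epicatechin, (2R,3R) | Oc1cc(O)c2c(c1)O[C@H](c1ccc(O)c(O)c1)[C@H](O)C2 | starting material
2 | 3,5,7,3′,4′-penta-O-benzyl-(−)-epicatechin | c1ccccc1COc1cc(OCc3ccccc3)c2c(c1)O[C@H](c1ccc(OCc3ccccc3)c(OCc3ccccc3)c1)[C@H](OCc3ccccc3)C2 | intermediate
3 | 8-bromo-3,5,7,3′,4′-penta-O-benzylepicatechin | Brc1c(OCc3ccccc3)cc(OCc3ccccc3)c2c1O[C@H](c1ccc(OCc3ccccc3)c(OCc3ccccc3)c1)[C@H](OCc3ccccc3)C2 | intermediate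
4 | (E)-1,2-bis(4,4,5,5-tetramethyl-1,3,2-dioxaborolan-2-yl)ethene | CC1(C)OB(/C=C/B2OC(C)(C)C(C)(C)O2)OC1(C)C | starting material
5 | (E)-alkenyl pinacol boronate at C8 of penta-O-benzylepicatechin | CC1(C)OB(OC1(C)C)/C=C/c1c(OCc3ccccc3)cc(OCc3ccccc3)c2c1O[C@H](c1ccc(OCc3ccccc3)c(OCc3ccccc3)c1)[C@H](OCc3ccccc3)C2 | intermediate
6 | (E)-2-(penta-O-benzylepicatechin-8-yl)ethenyl acetate | CC(=O)O/C=C/c1c(OCc3ccccc3)cc(OCc3ccccc3)c2c1O[C@H](c1ccc(OCc3ccccc3)c(OCc3ccccc3)c1)[C@H](OCc3ccccc3)C2 | intermediate
7 | 3,4,5-tris(benzyloxy)benzaldehyde | O=Cc1cc(OCc2ccccc2)c(OCc2ccccc2)c(OCc2ccccc2)c1 | starting material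
8 | 1,2,3-tris(benzyloxy)-5-(dimethoxymethyl)benzene | COC(OC)c1cc(OCc2ccccc2)c(OCc2ccccc2)c(OCc2ccccc2)c1 | intermediate
9 | 3,5-bis(benzyloxy)phenol | Oc1cc(OCc2ccccc2)cc(OCc2ccccc2)c1 | starting material
10 | 1,2,3-tris(benzyloxy)-5-[chloro(methoxy)methyl]benzene (racemic, not isolated) | COC(Cl)c1cc(OCc2ccccc2)c(OCc2ccccc2)c(OCc2ccccc2)c1 | intermediate
11 | 1,3-bis(benzyloxy)-5-{methoxy[3,4,5-tris(benzyloxy)phenyl]methoxy}benzene (racemic) | COC(Oc1cc(OCc2ccccc2)cc(OCc2ccccc2)c1)c1cc(OCc2ccccc2)c(OCc2ccccc2)c(OCc2ccccc2)c1 | intermediate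
12 | [3,5-bis(benzyloxy)phenyl][3,4,5-tris(benzyloxy)benzylidene]oxonium ion (not isolated) | c1ccccc1COc1cc(OCc2ccccc2)cc(c1)[O+]=Cc1cc(OCc2ccccc2)c(OCc2ccccc2)c(OCc2ccccc2)c1 | intermediate
13 | open C4 cation after C2–C3 bond formation, (2R,3S), ring C not yet closed (not isolated) | c1ccccc1COc1cc(OCc3ccccc3)cc(c1)O[C@H](c1cc(OCc3ccccc3)c(OCc3ccccc3)c(OCc3ccccc3)c1)[C@@H](OC(C)=O)[CH+]c1c(OCc3ccccc3)cc(OCc3ccccc3)c2c1O[C@H](c1ccc(OCc3ccccc3)c(OCc3ccccc3)c1)[C@H](OCc3ccccc3)C2 | intermediate
14 | 3-O-acetyl-5,7,3′,4′,5′-penta-O-benzylgallocatechin-(4α→8)-3,5,7,3′,4′-penta-O-benzylepicatechin | c1ccccc1COc1cc(OCc3ccccc3)c2c(c1)O[C@H](c1cc(OCc3ccccc3)c(OCc3ccccc3)c(OCc3ccccc3)c1)[C@@H](OC(C)=O)[C@@H]2c1c(OCc3ccccc3)cc(OCc3ccccc3)c2c1O[C@H](c1ccc(OCc3ccccc3)c(OCc3ccccc3)c1)[C@H](OCc3ccccc3)C2 | intermediate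
15 | 5,7,3′,4′,5′-penta-O-benzylgallocatechin-(4α→8)-3,5,7,3′,4′-penta-O-benzylepicatechin | c1ccccc1COc1cc(OCc3ccccc3)c2c(c1)O[C@H](c1cc(OCc3ccccc3)c(OCc3ccccc3)c(OCc3ccccc3)c1)[C@@H](O)[C@@H]2c1c(OCc3ccccc3)cc(OCc3ccccc3)c2c1O[C@H](c1ccc(OCc3ccccc3)c(OCc3ccccc3)c1)[C@H](OCc3ccccc3)C2 | intermediate
16 | gallocatechin-(4α→8)-epicatechin, (2R,3S,4S)-2-(3,4,5-trihydroxyphenyl)-4-[(2R,3R)-2-(3,4-dihydroxyphenyl)-3,5,7-trihydroxychroman-8-yl]chroman-3,5,7-triol | Oc1cc(O)c2c(c1)O[C@H](c1cc(O)c(O)c(O)c1)[C@@H](O)[C@@H]2c1c(O)cc(O)c2c1O[C@H](c1ccc(O)c(O)c1)[C@H](O)C2 | target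

**Step count.** Total: 9 steps. Longest linear sequence: 7 steps (steps 1, 2, 3, 4, 7, 8, 9); steps 5 and 6 form the second branch.

**Steps most likely to fail**

1. Step 7 (bears the label). What may go wrong:
   - insufficient facial discrimination by the ion pair, so that both all-trans diastereomers form;
   - Friedel–Crafts capture of the oxocarbenium ion by the free C6 of the epicatechin unit or by ring A of the acetal;
   - acid-induced oligomerisation of the electron-rich styrene;
   - loss of the aryloxy group instead of the methoxy group on ionisation.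

   Fallback with known chemistry, setting out from 2 and coming back at 14: commercial (+)-gallocatechin F1 is benzylated at its five phenols (BnBr, K2CO3, DMF) to 5,7,3′,4′,5′-penta-O-benzylgallocatechin F2. F2 is oxidised at C4 with DDQ in the presence of 2-ethoxyethanol to the 4-(2-ethoxyethoxy) ether F3, which is acetylated (Ac2O, DMAP, pyridine) to the 3-O-acetate F4. TMSOTf (catalytic) in CH2Cl2 at −78 °C ionises F4 to the C4 cation, which C8 of 2 (used in excess) should capture trans to the 3-acetoxy group, giving 14. Here the upper stereocentres are bought and only C4 is relayed from C3.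

2. Step 4. What may go wrong: protodeboronation of the electron-rich alkenylboronate, oxidative homocoupling to the diene, or hydrolysis of the enol acetate to the arylacetaldehyde on work-up. Fallback, setting out from 3 and coming back at 6 (it also bypasses step 3): bromine–lithium exchange on 3 (n-BuLi, THF, −78 °C) and opening of ethylene oxide (BF3·OEt2) give 2-(penta-O-benzylepicatechin-8-yl)ethanol F5. Oxidation with DMP/NaHCO3 gives (penta-O-benzylepicatechin-8-yl)acetaldehyde F6. Enol acetylation under equilibrating conditions (Ac2O, KOAc, 100 °C) should favour the E isomer 6, because the two ortho oxygens disfavour the Z isomer.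

3. Step 6. What may go wrong: C-alkylation of the ambident phloroglucinol-type phenoxide instead of O-alkylation, or hydrolysis of the chloro ether or of the mixed acetal during isolation. Fallback, setting out from 7 and coming back at 11: NaBH4 reduction of 7 gives 3,4,5-tris(benzyloxy)benzyl alcohol F7. Mitsunobu etherification with 9 (PPh3, DIAD, THF) gives 3,5-bis(benzyloxy)phenyl 3,4,5-tris(benzyloxy)benzyl ether F8. DDQ in CH2Cl2/MeOH with 4 Å MS at 0 °C abstracts hydride from the trialkoxybenzylic position, and methanol captures the cation to give 11.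

**Further compounds**

F1 | step 7 | (+)-gallocatechin, (2R,3S) (commercial) | Oc1cc(O)c2c(c1)O[C@H](c1cc(O)c(O)c(O)c1)[C@@H](O)C2
F2 | step 7 | 5,7,3′,4′,5′-penta-O-benzyl-(+)-gallocatechin | c1ccccc1COc1cc(OCc3ccccc3)c2c(c1)O[C@H](c1cc(OCc3ccccc3)c(OCc3ccccc3)c(OCc3ccccc3)c1)[C@@H](O)C2
F3 | step 7 | (2R,3S,4S)-4-(2-ethoxyethoxy)-5,7,3′,4′,5′-penta-O-benzylgallocatechin | c1ccccc1COc1cc(OCc3ccccc3)c2c(c1)O[C@H](c1cc(OCc3ccccc3)c(OCc3ccccc3)c(OCc3ccccc3)c1)[C@@H](O)[C@H]2OCCOCC
F4 | step 7 | (2R,3S,4S)-3-O-acetyl-4-(2-ethoxyethoxy)-5,7,3′,4′,5′-penta-O-benzylgallocatechin | c1ccccc1COc1cc(OCc3ccccc3)c2c(c1)O[C@H](c1cc(OCc3ccccc3)c(OCc3ccccc3)c(OCc3ccccc3)c1)[C@@H](OC(C)=O)[C@H]2OCCOCC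
F5 | step 4 | 2-(penta-O-benzylepicatechin-8-yl)ethanol | OCCc1c(OCc3ccccc3)cc(OCc3ccccc3)c2c1O[C@H](c1ccc(OCc3ccccc3)c(OCc3ccccc3)c1)[C@H](OCc3ccccc3)C2
F6 | step 4 | (penta-O-benzylepicatechin-8-yl)acetaldehyde | O=CCc1c(OCc3ccccc3)cc(OCc3ccccc3)c2c1O[C@H](c1ccc(OCc3ccccc3)c(OCc3ccccc3)c1)[C@H](OCc3ccccc3)C2
F7 | step 6 | 3,4,5-tris(benzyloxy)benzyl alcohol | OCc1cc(OCc2ccccc2)c(OCc2ccccc2)c(OCc2ccccc2)c1
F8 | step 6 | 3,5-bis(benzyloxy)phenyl 3,4,5-tris(benzyloxy)benzyl ether | c1ccccc1COc1cc(OCc2ccccc2)cc(c1)OCc1cc(OCc2ccccc2)c(OCc2ccccc2)c(OCc2ccccc2)c1
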